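**Retrosynthetic overview**

1. Target 21 is cut at the bond between the bridging CH2 and ring A. This bond comes from conjugate addition of the free enolic carbon of 2-propanoylfilicinic acid 19 (from 17 by gem-dimethylation) to the ortho-quinone methide of ring B, which is stored as the benzylic methyl ether 16.
2. 16 comes from 14 by acidic methanolysis. 14 comes from 10 and amide 11 by lithiation of C8 and acylation, which forms the C8–acetyl bond.
3. 10 comes from chromene 5 by lithiation at C6 between the two methoxymethyl ethers, formylation, reduction and silylation. 5 comes from phloroglucinol 1 and enal 2.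
4. Ring order: ring B is bought as phloroglucinol, pyran ring C is closed onto it in step 1, and ring A is made separately and joined last.
5. Feature: benzene ring B is hexasubstituted, with the acetyl group on C8 (between C8a–O1 and the C7 hydroxyl) and the bridge on C6 (between the C5 and C7 hydroxyls). Because the three carbons of phloroglucinol are equivalent, annulation of ring C cannot give a regioisomer, and C6 and C8 are then addressed one after the other.

Key step: step 6

Remark: ring A is a cyclic β-triketone drawn as one enol tautomer; the tautomers equilibrate and the target has no stereocentre, so no step has to control configuration.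

**Route**

Step 1
Reactants: 1 phloroglucinol; 2 3-methylbut-2-enal
Product: 4 2,2-dimethyl-2H-chromene-5,7-diol, via alkylidene cyclohexadienone 3 (not isolated)
Conditions: pyridine, 110 °C; 1 in threefold excess
Reagents that add atoms: none
Why: Knoevenagel-type condensation of 1 with the enal gives dienone 3, which closes by oxa-6π electrocyclisation; the symmetry of 1 allows only one chromene, and the excess of 1 should limit a second annulation.

Step 2
Reactants: 4 2,2-dimethyl-2H-chromene-5,7-diol
Product: 5 5,7-bis(methoxymethoxy)-2,2-dimethyl-2H-chromene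
Conditions: MOMCl, i-Pr2NEt, CH2Cl2, 0 °C to rt
Reagents that add atoms: chloromethyl methyl ether, COCCl
Why: O-alkylation of both unhindered phenols with a reactive α-chloro ether; the two acetal ethers then serve as directing groups for both lithiations.

Step 3
Reactants: 5 5,7-bis(methoxymethoxy)-2,2-dimethyl-2H-chromene
Product: 8 5,7-bis(methoxymethoxy)-2,2-dimethyl-2H-chromene-6-carbaldehyde, via C6 aryllithium 6 (not isolated), via lithium hemiaminal alkoxide 7 (not isolated)
Conditions: n-C4H9Li, TMEDA, THF, 0 °C; DMF, 0 °C to rt; aq NH4Cl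
Reagents that add atoms: N,N-dimethylformamide, CN(C)C=O
Why: Directed ortho-metalation: C6–H lies between two chelating methoxymethyl ethers, which direct more strongly than the hindered pyran oxygen beside C8, so deprotonation should occur at C6, and DMF formylates the aryllithium through adduct 7.

Step 4
Reactants: 8 5,7-bis(methoxymethoxy)-2,2-dimethyl-2H-chromene-6-carbaldehyde
Product: 9 [5,7-bis(methoxymethoxy)-2,2-dimethyl-2H-chromen-6-yl]methanol
Conditions: NaBH4, MeOH, 0 °C
Reagents that add atoms: none
Why: Hydride reduction of an aryl aldehyde; the chromene alkene and the acetals are inert to NaBH4.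

Step 5
Reactants: 9 [5,7-bis(methoxymethoxy)-2,2-dimethyl-2H-chromen-6-yl]methanol
Product: 10 6-(tert-butyldimethylsilyloxymethyl)-5,7-bis(methoxymethoxy)-2,2-dimethyl-2H-chromene
Conditions: TBSCl, imidazole, DMF, rt
Reagents that add atoms: tert-butyldimethylsilyl chloride, CC(C)(C)[Si](C)(C)Cl
Why: Standard silylation of a primary benzylic alcohol; it removes the acidic hydroxyl before the second lithiation and gives an ether that tolerates n-C4H9Li.

Step 6
Reactants: 10 6-(tert-butyldimethylsilyloxymethyl)-5,7-bis(methoxymethoxy)-2,2-dimethyl-2H-chromene; 11 N-methoxy-N-methylacetamide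
Product: 14 8-acetyl-6-(tert-butyldimethylsilyloxymethyl)-5,7-bis(methoxymethoxy)-2,2-dimethyl-2H-chromene, via C8 aryllithium 12 (not isolated), via chelated tetrahedral adduct 13 (not isolated)
Conditions: n-C4H9Li, TMEDA, THF, −20 to 0 °C; 11 (2 equiv), −78 to 0 °C; aq NH4Cl
Reagents that add atoms: none
Why: n-C4H9Li·TMEDA binds to the oxygens of the C7 methoxymethyl ether and to pyran oxygen O1, and this pre-complex delivers the base to C8–H, the only arene hydrogen of ring B, to give aryllithium 12 (directed ortho-metalation). Aryllithium 12 adds to the carbonyl of 11 to give alkoxide 13, whose five-membered lithium chelate with the N-methoxy oxygen persists until the aqueous quench, so the methyl ketone is released only then and cannot take up a second aryllithium. The closest known reactions are the ortho-lithiation of methoxymethyl aryl ethers and the Weinreb ketone synthesis from aryllithiums. No ring is closed and no stereocentre is formed. The step needs only site selectivity of deprotonation: C8 is flanked by two ether oxygens, the C4 vinylic hydrogen has one remote director, and the CH2OSi hydrogens are shielded by the bulky silyl group, while lithiation at or below 0 °C should suppress silyl migration from oxygen to carbon. Adding 11 in excess at −78 °C counters proton transfer from the amide to the hindered aryllithium.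

Step 7
Reactants: 14 8-acetyl-6-(tert-butyldimethylsilyloxymethyl)-5,7-bis(methoxymethoxy)-2,2-dimethyl-2H-chromene
Product: 16 1-[5,7-dihydroxy-6-(methoxymethyl)-2,2-dimethyl-2H-chromen-8-yl]ethan-1-one, via ortho-hydroxybenzyl alcohol 15 (not isolated)
Conditions: HCl (1.25 M in MeOH), dilute, rt to 40 °C; NaHCO3 before concentration
Reagents that add atoms: methanol, CO
Why: Acidic methanolysis cleaves the silyl ether and both acetals to alcohol 15, whose strongly stabilised benzylic cation is captured by the solvent (SN1 etherification), so the storable methyl ether 16 should be isolated instead of the self-condensing alcohol.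

Step 8
Reactants: 17 1-(2,4,6-trihydroxyphenyl)propan-1-one
Product: 19 3,5-dihydroxy-4,4-dimethyl-2-propanoylcyclohexa-2,5-dien-1-one, via mono-C-methyl ketone 18 (not isolated)
Conditions: NaOCH3, CH3I (2.2 equiv), MeOH, 0 °C to rt; aq HCl
Reagents that add atoms: iodomethane, CI
Why: Known dearomatising C-methylation of acylphloroglucinol anions: the methylated carbon of 18 is the most electron-rich site of its anion and should take the second methyl group, and the 3,5-dimethyl and trimethyl by-products to be expected are removed by chromatography.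

Step 9
Reactants: 16 1-[5,7-dihydroxy-6-(methoxymethyl)-2,2-dimethyl-2H-chromen-8-yl]ethan-1-one; 19 3,5-dihydroxy-4,4-dimethyl-2-propanoylcyclohexa-2,5-dien-1-one
Product: 21 2-[(8-acetyl-5,7-dihydroxy-2,2-dimethyl-2H-chromen-6-yl)methyl]-3,5-dihydroxy-4,4-dimethyl-6-propanoylcyclohexa-2,5-dien-1-one, via ortho-quinone methide 20 (not isolated)
Conditions: p-TsOH·H2O (10 mol%), 1,4-dioxane, 40 °C; 16 added slowly to 19 (1.5 equiv)
Reagents that add atoms: none
Why: Acid-promoted loss of methanol from 16 gives quinone methide 20, which takes up the only free enolic carbon of triketone 19 in a Michael addition; neither partner has another free nucleophilic carbon, and slow addition of 16 to excess 19 should limit self-capture.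

**Compound list**

1 | phloroglucinol (benzene-1,3,5-triol) | Oc1cc(O)cc(O)c1 | starting material
2 | 3-methylbut-2-enal | CC(C)=CC=O | starting material
3 | 3,5-dihydroxy-6-(3-methylbut-2-en-1-ylidene)cyclohexa-2,4-dien-1-one | CC(C)=CC=C1C(=O)C=C(O)C=C1O | intermediate (not isolated)
4 | 2,2-dimethyl-2H-chromene-5,7-diol | CC1(C)C=Cc2c(O)cc(O)cc2O1 | intermediate
5 | 5,7-bis(methoxymethoxy)-2,2-dimethyl-2H-chromene | COCOc1cc(OCOC)c2C=CC(C)(C)Oc2c1 | intermediate
6 | [5,7-bis(methoxymethoxy)-2,2-dimethyl-2H-chromen-6-yl]lithium | [Li]c1c(OCOC)cc2OC(C)(C)C=Cc2c1OCOC | intermediate (not isolated)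
7 | lithium [5,7-bis(methoxymethoxy)-2,2-dimethyl-2H-chromen-6-yl](dimethylamino)methanolate | [Li]OC(N(C)C)c1c(OCOC)cc2OC(C)(C)C=Cc2c1OCOC | intermediate (not isolated)
8 | 5,7-bis(methoxymethoxy)-2,2-dimethyl-2H-chromene-6-carbaldehyde | O=Cc1c(OCOC)cc2OC(C)(C)C=Cc2c1OCOC | intermediate
9 | [5,7-bis(methoxymethoxy)-2,2-dimethyl-2H-chromen-6-yl]methanol | OCc1c(OCOC)cc2OC(C)(C)C=Cc2c1OCOC | intermediate
10 | 6-(tert-butyldimethylsilyloxymethyl)-5,7-bis(methoxymethoxy)-2,2-dimethyl-2H-chromene | COCOc1cc2c(c(OCOC)c1CO[Si](C)(C)C(C)(C)C)C=CC(C)(C)O2 | intermediate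
11 | N-methoxy-N-methylacetamide | CON(C)C(C)=O | starting material
12 | [6-(tert-butyldimethylsilyloxymethyl)-5,7-bis(methoxymethoxy)-2,2-dimethyl-2H-chromen-8-yl]lithium | [Li]c1c(OCOC)c(CO[Si](C)(C)C(C)(C)C)c(OCOC)c2C=CC(C)(C)Oc12 | intermediate (not isolated)
13 | lithium 1-[6-(tert-butyldimethylsilyloxymethyl)-5,7-bis(methoxymethoxy)-2,2-dimethyl-2H-chromen-8-yl]-1-[methoxy(methyl)amino]ethan-1-olate | CON(C)C(C)(O[Li])c1c(OCOC)c(CO[Si](C)(C)C(C)(C)C)c(OCOC)c2C=CC(C)(C)Oc12 | intermediate (not isolated)
14 | 8-acetyl-6-(tert-butyldimethylsilyloxymethyl)-5,7-bis(methoxymethoxy)-2,2-dimethyl-2H-chromene | COCOc1c(C(C)=O)c2c(c(OCOC)c1CO[Si](C)(C)C(C)(C)C)C=CC(C)(C)O2 | intermediate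
15 | 1-[5,7-dihydroxy-6-(hydroxymethyl)-2,2-dimethyl-2H-chromen-8-yl]ethan-1-one | CC(=O)c1c(O)c(CO)c(O)c2C=CC(C)(C)Oc12 | intermediate (not isolated)
16 | 1-[5,7-dihydroxy-6-(methoxymethyl)-2,2-dimethyl-2H-chromen-8-yl]ethan-1-one | COCc1c(O)c(C(C)=O)c2OC(C)(C)C=Cc2c1O | intermediate
17 | 1-(2,4,6-trihydroxyphenyl)propan-1-one | CCC(=O)c1c(O)cc(O)cc1O | starting material
18 | 1-(2,4,6-trihydroxy-3-methylphenyl)propan-1-one | CCC(=O)c1c(O)cc(O)c(C)c1O | intermediate (not isolated)
19 | 3,5-dihydroxy-4,4-dimethyl-2-propanoylcyclohexa-2,5-dien-1-one (2-propanoylfilicinic acid) | CCC(=O)C1=C(O)C(C)(C)C(O)=CC1=O | intermediate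
20 | 8-acetyl-7-hydroxy-2,2-dimethyl-6-methylidene-2H-chromen-5(6H)-one | C=C1C(=O)C2=C(OC(C)(C)C=C2)C(C(C)=O)=C1O | intermediate (not isolated)
21 | 2-[(8-acetyl-5,7-dihydroxy-2,2-dimethyl-2H-chromen-6-yl)methyl]-3,5-dihydroxy-4,4-dimethyl-6-propanoylcyclohexa-2,5-dien-1-one | CCC(=O)C1=C(O)C(C)(C)C(O)=C(Cc2c(O)c3c(c(C(C)=O)c2O)OC(C)(C)C=C3)C1=O | target

**Step count**

Total: 9 steps. Longest linear sequence: 8 steps (steps 1 to 7, then step 9); step 8 is a one-step side branch.

**Steps most likely to fail**

Step 9. The quinone methide may be captured by its own precursor with loss of the C1 unit, or the methylene bridge may be exchanged under acid, so that symmetrical dimers form instead of the mixed one. The fallback avoids a free quinone methide and sets out from 14. Desilylation with (n-C4H9)4NF in THF should give 1-[6-(hydroxymethyl)-5,7-bis(methoxymethoxy)-2,2-dimethyl-2H-chromen-8-yl]ethan-1-one F1. CH3SO2Cl and Et3N in CH2Cl2 at 0 °C should convert it into 1-[6-(chloromethyl)-5,7-bis(methoxymethoxy)-2,2-dimethyl-2H-chromen-8-yl]ethan-1-one F2, used crude. C-Alkylation of the potassium salt of 19 with this chloride in aqueous KOH and toluene at 0 °C, conditions under which acylphloroglucinol anions are alkylated at carbon by benzylic and allylic halides, should give 2-{[8-acetyl-5,7-bis(methoxymethoxy)-2,2-dimethyl-2H-chromen-6-yl]methyl}-3,5-dihydroxy-4,4-dimethyl-6-propanoylcyclohexa-2,5-dien-1-one F3. Methanolic HCl at rt then removes both acetals, and the sequence comes back to the route at target 21.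

Step 6. Proton transfer from the amide to the hindered aryllithium, or deprotonation at the silyloxymethyl carbon followed by silyl migration, may return starting material or a rearranged carbinol. The fallback uses no organolithium and sets out from 10. Iodination of C8, the only free arene carbon, with N-iodosuccinimide and NaHCO3 in MeCN at 0 °C should give tert-butyl{[8-iodo-5,7-bis(methoxymethoxy)-2,2-dimethyl-2H-chromen-6-yl]methoxy}dimethylsilane F4. Stille coupling with tributyl(1-ethoxyvinyl)stannane, catalysed by Pd(PPh3)4 (zerovalent palladium) with CuI and CsF in DMF at 60 °C, should give tert-butyl{[8-(1-ethoxyethenyl)-5,7-bis(methoxymethoxy)-2,2-dimethyl-2H-chromen-6-yl]methoxy}dimethylsilane F5. Brief hydrolysis of the enol ether with oxalic acid in wet THF at 0 °C then comes back to the route at 14.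

Step 3. Deprotonation at C8 beside the pyran oxygen may compete with deprotonation at C6 and give a mixture of regioisomeric aldehydes. The fallback places the formyl group on a symmetric arene before ring C is built and sets out from 1.
- Monosilylation of excess 1 with triisopropylsilyl chloride and imidazole in DMF should give 5-[tri(propan-2-yl)silyloxy]benzene-1,3-diol F6.
- MOMCl and i-Pr2NEt should give [3,5-bis(methoxymethoxy)phenoxy]tri(propan-2-yl)silane F7.
- Lithiation with n-C4H9Li and TMEDA in THF at 0 °C can occur only between the two acetal ethers, because the bulky silyl ether blocks its own ortho positions; DMF should then give 2,6-bis(methoxymethoxy)-4-[tri(propan-2-yl)silyloxy]benzaldehyde F8.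
- (n-C4H9)4NF in THF should give 4-hydroxy-2,6-bis(methoxymethoxy)benzaldehyde F9.
- Annulation of this phenol with 2 in pyridine at 120 °C can use either of its two equivalent ortho carbons and so comes back to the route at 8 as a single regioisomer.

**Further compounds**

F1 | step 9 | 1-[6-(hydroxymethyl)-5,7-bis(methoxymethoxy)-2,2-dimethyl-2H-chromen-8-yl]ethan-1-one | COCOc1c(C(C)=O)c2c(c(OCOC)c1CO)C=CC(C)(C)O2
F2 | step 9 | 1-[6-(chloromethyl)-5,7-bis(methoxymethoxy)-2,2-dimethyl-2H-chromen-8-yl]ethan-1-one | COCOc1c(C(C)=O)c2c(c(OCOC)c1CCl)C=CC(C)(C)O2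
F3 | step 9 | 2-{[8-acetyl-5,7-bis(methoxymethoxy)-2,2-dimethyl-2H-chromen-6-yl]methyl}-3,5-dihydroxy-4,4-dimethyl-6-propanoylcyclohexa-2,5-dien-1-one | CCC(=O)C1=C(O)C(C)(C)C(O)=C(Cc2c(OCOC)c3c(c(C(C)=O)c2OCOC)OC(C)(C)C=C3)C1=O
F4 | step 6 | tert-butyl{[8-iodo-5,7-bis(methoxymethoxy)-2,2-dimethyl-2H-chromen-6-yl]methoxy}dimethylsilane | COCOc1c(I)c2c(c(OCOC)c1CO[Si](C)(C)C(C)(C)C)C=CC(C)(C)O2
F5 | step 6 | tert-butyl{[8-(1-ethoxyethenyl)-5,7-bis(methoxymethoxy)-2,2-dimethyl-2H-chromen-6-yl]methoxy}dimethylsilane | CCOC(=C)c1c(OCOC)c(CO[Si](C)(C)C(C)(C)C)c(OCOC)c2C=CC(C)(C)Oc12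
F6 | step 3 | 5-[tri(propan-2-yl)silyloxy]benzene-1,3-diol | CC(C)[Si](Oc1cc(O)cc(O)c1)(C(C)C)C(C)C
F7 | step 3 | [3,5-bis(methoxymethoxy)phenoxy]tri(propan-2-yl)silane | COCOc1cc(OCOC)cc(O[Si](C(C)C)(C(C)C)C(C)C)c1
F8 | step 3 | 2,6-bis(methoxymethoxy)-4-[tri(propan-2-yl)silyloxy]benzaldehyde | COCOc1cc(O[Si](C(C)C)(C(C)C)C(C)C)cc(OCOC)c1C=O
F9 | step 3 | 4-hydroxy-2,6-bis(methoxymethoxy)benzaldehyde | COCOc1cc(O)cc(OCOC)c1C=O
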